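Early times are where you read a race between paths, so start there: you have one earlier run, alpha, and must rank four new flasks of substrate and catalyst.

| flask | substrate | catalyst | temperature | remark | time |
|---|---|---|---|---|---|
| alpha | 0.30 M | 3.4 mol% | −20 °C | run made earlier |  |
| Friday's | 1.2 M | 5 mol% | 0 °C |  | 25 min |
| Tuesday's | 0.30 M | 5 mol% | −20 °C |  | 25 min |
| Monday's | 1.2 M | 5 mol% | −20 °C |  | 25 min |
| Wednesday's | 0.30 M | 5 mol% | 0 °C |  | 25 min |

alpha run (percent of the substrate charged)

| time / min | target / % | substrate / % |
|---|---|---|
| 0.667 | 3 | 98 |
| 1.33 | 5 | 91 |
| 2.50 | 9 | 85 |
| 5.00 | 11 | 69 |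
| 8.00 | 17 | 52 |

(each reading ± 1.5 percentage points)

- the analysis behind the earlier runs scatters by 1.5 percentage points, standard deviation
- in a conversion other conformer counts as not yet reacted
- the earlier runs do not show what temperature does; that part of a forecast is a guess
- no earlier run changes the charge of catalyst; that part of a forecast is a guess

- ranking by amount of target, in percent of the substrate charged, from high to low, at 25 min (Friday's / Tuesday's / Monday's / Wednesday's)
- the same order at 2.5 min (Friday's / Tuesday's / Monday's / Wednesday's)
- the amount of target, in percent of the substrate charged of the flask you put first, at 25 min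
- the amount of target, in percent of the substrate charged of the flask you put last, at 25 min

Two numbers in alpha don't go together. By 8.00 min substrate has fallen to 52 %, a loss of 48 percentage points, yet target stands at 17 %. The missing 31 points far exceed a scatter of 1.5 points, so substrate must leave by a second path as well; call it the leak.

Here is my own reckoning. Take the target path as pseudo-first-order in substrate, with its rate constant proportional to [catalyst], and let the leak need no catalyst. Both assumptions about catalyst are guesses, since no earlier run varies the charge. Alpha's [catalyst] is 0.0102 M and its target-to-leak ratio, read at that one time and carrying the scatter, is 0.548, which gives an estimate of 0.0186 M for the crossing concentration, the [catalyst] at which the catalysed path and the leak take substrate equally fast at −20 °C. The selectivity at that temperature is then [catalyst] over [catalyst] plus the crossing concentration. Monday's, at 0.0600 M, stands above the crossing and is reckoned at 76.3 %. Tuesday's, at 0.0150 M, stands below it and is reckoned at 44.6 %. Friday's and Wednesday's are warmer, and what that does is a guess.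

The forecast ranks Monday's > Friday's > Tuesday's > Wednesday's at 25 min and Friday's > Monday's > Wednesday's > Tuesday's at 2.5 min. It gives 75 % for its first flask and 38 % for its last, on the ground that “Warm flasks therefore lead early but finish less selectively”.

The flasks give Monday's > Friday's > Wednesday's > Tuesday's at 25 min and Friday's > Monday's > Wednesday's > Tuesday's at 2.5 min. Monday's holds 81.3 % target, Wednesday's 51.5 % and Tuesday's 46.1 %.

    substrate + catalyst → catalyst + target (k = 2.97 /M/min, Ea = 40.0 kJ/mol)
    substrate ⇌ dormant form (K = 1.57, k = 0.0311 /min, Ea = 82.0 kJ/mol, ΔH = 20.0 kJ/mol)
    catalyst + other conformer → catalyst + isomer of the product (k = 4.34 /M/min, Ea = 35.0 kJ/mol)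
    substrate ⇌ other conformer (K = 0.640, k = 0.0193 /min, Ea = 74.0 kJ/mol, ΔH = −2.00 kJ/mol)
    (constants at −20 °C)

My selectivity for Monday's was 76.3 %, a share of the substrate used; at 25.0 min that flask holds 81.3 % target and has 9.54 % of the charge parked as dormant form. Without the turning of substrate into dormant form its target reaches 90.4 %, and the time allowed is the other part named here, since at 250 min it reaches 90.9 %. The neighbour of Monday's with 12 mol% of catalyst has a [catalyst] of 0.144 M and a crossing share of 88.6 %, and at 25.0 min that flask holds 91.6 % target.

(The numbers in the tables are calculated for an exercise; scatter was added.)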